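**Structural features**

The target is an 8-O-4' neolignan made of two arenes and no other ring. Ring A is a 4-hydroxy-3,5-dimethoxyphenyl group whose C1 carries the chain C7H(OH)–C8H(OAr)–C9H2OH. The oxygen on C8 is also the phenolic oxygen O4' of ring B, a 2,6-dimethoxyphenyl ether that carries the chain C7'H2–C8'H(OH)–C9'H2OH para to O4'. C7 (S) and C8 (R) are neighbours and stand anti (erythro); C8' (S) sits on the far side of ring B, so nothing at C7 or C8 can control it. The fragile part is the free phenol para to the C7 carbinol: acid or base can open a quinone methide, which epimerises C7 or expels C9 as formaldehyde, and the benzylic C7–O bond is open to ionisation and hydrogenolysis; both rings are also electron-rich and sensitive to oxidants. The real difficulty is the C8–O4' bond, which joins a secondary carbon lying between two oxygenated carbons to a phenol oxygen screened by two ortho methoxy groups, with C8 defined relative to C7. The key step uses the fact that C7, C8 and C9 are three single carbons in a row from C1 of ring A, each bearing one oxygen. Each can be brought in as a one-carbon unit bound to boron, and the insertion that forms the C7–C8 bond leaves chlorine and boron together on C8, the activation needed to bring in first the hindered O4' and then C9.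

**Logic of the disconnections**

27 ⇒ 26 ⇒ 25. The bonds cut are O4–CH2Ph and O7–CH2Ph, then the two C–O bonds of the isopropylidene ketal on O8' and O9'. The free phenol para to the C7 carbinol and the 1,2-diol cannot pass through organolithium, alkoxide and Lewis acid steps. The gain is that the labile p-hydroxybenzyl alcohol exists only in the last flask. The forward demand is that the ketal is hydrolysed with weak acid while O4 and O7 are still capped, and that the last step is neutral and breaks the O–CH2Ph bonds and not C7–O.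

25 ⇒ 20 + 21. The C8–C9 bond is cut and the C9–O bond is traced back to a C9–B bond. C9 is one carbon with one oxygen, the retron of a one-carbon insertion into the C8–B bond followed by oxidation, and the insertion proceeds with retention at C8. The gain is that 20 holds only the two adjacent stereocentres and the boron that built them. The demand is that the hindered, aryloxy-bearing C8 migrates cleanly, and that 24, whose boron is β to the aryloxy group, is oxidised in the same flask.

20 ⇒ 13 + 18. The C8–O4' bond is cut. In 13 the carbon carries chlorine next to boron, the one arrangement in which a hindered, weakly basic oxygen nucleophile can be expected to substitute at a secondary carbon, because boron captures the nucleophile first. The cut also divides the molecule into halves of similar size, so ring B and C8' leave the main line. The demand is clean inversion from the (S)-chloride to the (R)-ether, faster than chloride exchange at C8.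

13 ⇒ 9 + 10. The C7–C8 bond is cut. C8 with its chlorine and boron is one carbon (11, made from 10) inserted into the C7–B bond of 9; the diol on boron fixes C8 and C7 keeps its configuration. The gain is one stereocentre less, by the same kind of borate rearrangement that builds C7. The demand is that the auxiliary tells the two chlorines apart, that boron is not lost together with the β-oxygen, and that the new chloride does not epimerise.

9 ⇒ 8 ⇒ 2 + 5. First the O7–C7 bond is cut (substitution of chloride by a benzyl alkoxide with inversion), then the C1–C7 bond: ring A is delivered to the boron of 5 as 6 and moves from boron to carbon within 7. The gain is that all stereochemistry leaves the carbon skeleton and only the auxiliary remains chiral, and that ring A needs no boronic acid of its own. The demand is that 6 adds to boron and does not deprotonate 5, and that 8, a benzylic chloride on an electron-rich ring, is made in the presence of a chloride scavenger and used at once.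

5 ⇒ 3 + 4 and 2 ⇒ 1. The two B–O bonds to the diol and the O4–CH2Ph bond are cut. Both are single operations that lead to 1, 3 and 4, all taken as commercial. The only demands are complete removal of the liberated alcohol in the ester exchange and O-alkylation of a phenol flanked by two methoxy groups.

18 ⇒ 17 ⇒ 16 ⇒ 2 + 14. The ketal C–O bonds, two O–CH2Ph bonds and the C1'–C7' bond are cut. C8' cannot be controlled from C7 or C8, so it is taken from the chiral pool: the aryl–CH2 bond is made by opening an epoxide at its terminal carbon, and the stereocentre is never touched. An asymmetric dihydroxylation of an allyl arene would look shorter, but allyl arenes are a weak substrate class for that reaction and C8' epimers could not be removed later. The gain is that 2 feeds both rings. The demand is attack at the terminal epoxide carbon only.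

**Other disconnections considered**

Alternative 1: The cut is the C1–C7 bond. Aryllithium 6 would add to the chiral-pool aldehyde A2, a (2R)-2-aryloxy-3-silyloxypropanal, to give the protected target A1.
- In its favour: C8 comes from a glyceric acid unit, and the C8–O4' bond is made beforehand on an α-hydroxy ester, where substitution with inversion is well founded. On this bond Alternative 1 is the better plan, since the chosen route has to form it by an untested displacement. It is also shorter by two or three steps.
- Against it: A2 has an acidic C8–H next to the aldehyde, so the basic aryllithium may enolise it and erode C8, or expel silyloxide. C7 is set only by substrate control: the polar Felkin–Anh model predicts anti, but lithium chelation between the aldehyde and the aryloxy or methoxy oxygens favours syn, so a C7 mixture that must be separated is likely.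
- Comparison: the chosen plan sets C7 and C8 by the same auxiliary-controlled mechanism used twice, at the price of more steps and one unproven substitution. Both plans buy C8' from the chiral pool and are equal on that point.

Alternative 2: The cut removes the four C–H bonds at C7, C8, C7' and C8'. One enantiomer of Ru(OAc)2(BINAP) under H2 would reduce both (Z)-alkenes of the bis(α-oxycinnamic acid) A4 to the (S,S)-diacid A3.
- In its favour: one catalytic step sets C8 and C8' from flat precursors and uses the hidden likeness of the two arms. In economy of chirality (no auxiliary, no chiral-pool epoxide) it is better than the chosen plan.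
- Against it: C7 is a methylene in A3. The C7 hydroxyl would have to be introduced afterwards by benzylic oxidation, next to a second benzylic methylene (C7') and two electron-rich rings, with control of configuration; no dependable way to do this is evident. The alkene bearing the di-ortho-substituted aryloxy group is also a hindered substrate, and both acids must still be reduced.
- Comparison: the chosen plan carries the C7 oxygen from the first boron step and so reaches the correct oxidation level by construction. The two are equal in the final deprotection, since both remove benzyl ethers by hydrogenolysis.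

Alternative 3: The cut is the O4'–C4' bond, with ring B introduced in non-aromatic form. Rh2(OAc)4 would turn the diazo dione A6 into a rhodium carbenoid that inserts into the free C8 hydroxyl of the protected ring A triol A7, giving the enol ether A5. Ring B would then be aromatised and its two hydroxyls methylated.
- In its favour: the C8–O bond is never broken, so C8 is secure by construction, and O–H insertion tolerates hindered alcohols. On stereochemical safety at C8 it is better than step 9 of the chosen plan.
- Against it: A7, with both stereocentres, must first be made by some other asymmetric route. After coupling, the dione ring has to be dehydrogenated under oxidising conditions in the presence of ring A and two benzylic ethers, and then doubly methylated. A6 needs its own synthesis. The sequence is at least four steps longer.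
- Comparison: the chosen plan builds C7 and C8 and joins the halves in three consecutive boron steps with ring B already aromatic. It is equal to Alternative 3 in protecting-group load.

Key step: step 5

Remarks on the chemistry:
- Locants: C1–C9 are ring A and its chain, C1'–C9' are ring B and its chain, and O4' is the ether oxygen.
- With the (R,R)-diol on boron each rearrangement of a dichloromethyl borate should give the (S)-α-chloro boronate. Followed through the two inversions and the CIP rankings, this leads to (7S,8R), so one enantiomer of the auxiliary serves both cycles. The change of the C7 descriptor from (R) in 9 to (S) in 13 only reflects the replacement of boron by C8 in the ranking.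
- Diisopropyl (dichloromethyl)boronate 3, diol 4, (S)-benzyl glycidyl ether 14 and bromochloromethane 21 are taken as commercial.

Step 1
Reactants: 1 4-bromo-2,6-dimethoxyphenol
Product: 2 2-(benzyloxy)-5-bromo-1,3-dimethoxybenzene
Conditions: BnBr, K2CO3, DMF, 50 °C
Reagents that add atoms: benzyl bromide BrCc1ccccc1
Why: Williamson ether synthesis on the phenoxide; the benzyl ether withstands the organolithium, alkoxide and Lewis acid steps and serves both ring A and ring B.

Step 2
Reactants: 3 dipropan-2-yl (dichloromethyl)boronate; 4 (1R,2R)-1,2-dicyclohexylethane-1,2-diol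
Product: 5 (4R,5R)-4,5-dicyclohexyl-2-(dichloromethyl)-1,3,2-dioxaborolane
Conditions: Et2O, rt; then removal of i-PrOH under reduced pressure
Reagents that add atoms: none
Why: Transesterification of a boronic ester: the 1,2-diol replaces both isopropoxy groups and closes the five-membered dioxaborolane, driven by removal of volatile propan-2-ol. The dicyclohexyl diol gives a hydrolytically robust ester, so the auxiliary should stay on boron through all three carbon–carbon bond formations.

Step 3
Reactants: 2 2-(benzyloxy)-5-bromo-1,3-dimethoxybenzene; 5 (4R,5R)-4,5-dicyclohexyl-2-(dichloromethyl)-1,3,2-dioxaborolane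
Product: 8 (4R,5R)-2-{(S)-[4-(benzyloxy)-3,5-dimethoxyphenyl](chloro)methyl}-4,5-dicyclohexyl-1,3,2-dioxaborolane, via aryllithium 6 (not isolated), via lithium aryl(dichloromethyl)borate 7 (not isolated)
Conditions: 2, n-BuLi (0.98 equiv), THF, −78 °C; add 5, −78 °C; ZnCl2 (1.5 equiv), −78 °C → rt
Reagents that add atoms: none
Why: Bromine–lithium exchange gives 6, which adds to the boron of 5 to form borate 7, the same kind of intermediate as in a Matteson homologation but reached from the organometallic side. In the ZnCl2-assisted 1,2-shift the aryl group moves from boron to carbon while the (R,R)-diol selects which chlorine leaves, giving the (S)-chloride at C7. ZnCl2 also binds the chloride set free, which would otherwise epimerise this benzylic chloride; 8 is used crude and at once.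

Step 4
Reactants: 8 (4R,5R)-2-{(S)-[4-(benzyloxy)-3,5-dimethoxyphenyl](chloro)methyl}-4,5-dicyclohexyl-1,3,2-dioxaborolane
Product: 9 (4R,5R)-2-{(R)-(benzyloxy)[4-(benzyloxy)-3,5-dimethoxyphenyl]methyl}-4,5-dicyclohexyl-1,3,2-dioxaborolane
Conditions: BnOH, NaH, THF, 0 °C; then 8, DMSO, 0 °C → rt
Reagents that add atoms: benzyl alcohol OCc1ccccc1
Why: Alkoxide displacement on an α-chloro boronic ester: sodium benzyloxide adds to boron and shifts to C7 as chloride leaves, which inverts C7 to (R). C7 has no β-hydrogen, so elimination cannot compete.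

Step 5
Reactants: 9 (4R,5R)-2-{(R)-(benzyloxy)[4-(benzyloxy)-3,5-dimethoxyphenyl]methyl}-4,5-dicyclohexyl-1,3,2-dioxaborolane; 10 dichloromethane
Product: 13 (4R,5R)-2-{(1S,2S)-2-(benzyloxy)-2-[4-(benzyloxy)-3,5-dimethoxyphenyl]-1-chloroethyl}-4,5-dicyclohexyl-1,3,2-dioxaborolane, via dichloromethyllithium 11 (not isolated), via lithium alkyl(dichloromethyl)borate 12 (not isolated)
Conditions: 10, n-BuLi, THF, −100 °C; add 9; ZnCl2 (3 equiv), −100 °C → 15 °C; cold aq. NH4Cl work-up, used crude
Reagents that add atoms: none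
Why: 11 adds to the trigonal boron of 9 at −100 °C to give the tetracoordinate borate 12; the diol is C2-symmetric, so the two faces of boron are equivalent and no isomers arise at this stage. ZnCl2 binds a ring oxygen and one of the two diastereotopic chlorines, and C7 migrates from boron to the dichloromethyl carbon anti to that chlorine, which leaves; this forms the C7–C8 bond with retention at C7 and inversion at the carbenoid carbon. The closest known reaction type is the Matteson homologation of α-alkoxyalkyl boronic esters of C2-symmetric diols with LiCHCl2 and ZnCl2. No ring is closed. The one new stereocentre, C8, should be set as (S) by the (R,R)-diol in the same sense as in step 3, and C7 is carried through unchanged, so the later inversion at C8 gives the anti (erythro) pair. The step needs selection between the two chlorines, migration of carbon in preference to a ring oxygen, and survival of a product with a benzyloxy group β to boron and an epimerisable chloride. The first two are secured by the auxiliary and ZnCl2, used in excess because the ether oxygen at C7 also binds it and because it removes free chloride from solution. Loss of boron together with benzyloxide is held back by the low temperature, by the poor leaving-group ability of an alkoxide, and by ring A itself, whose para oxygen is twisted out of conjugation by the two flanking methoxy groups and so gives little help to ionisation at C7.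

Step 6
Reactants: 2 2-(benzyloxy)-5-bromo-1,3-dimethoxybenzene; 14 (2S)-2-[(benzyloxy)methyl]oxirane
Product: 16 (2S)-1-(benzyloxy)-3-[4-(benzyloxy)-3,5-dimethoxyphenyl]propan-2-ol, via arylmagnesium bromide 15 (not isolated)
Conditions: Mg, THF, 40 °C; then CuI (10 mol %), 14, −30 °C → 0 °C
Reagents that add atoms: none
Why: Copper-catalysed opening of a terminal epoxide by an aryl Grignard reagent at the unsubstituted carbon. The C–O bond at the stereocentre is not touched, so C8' keeps the configuration bought with 14 and is (S).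

Step 7
Reactants: 16 (2S)-1-(benzyloxy)-3-[4-(benzyloxy)-3,5-dimethoxyphenyl]propan-2-ol
Product: 17 (2S)-3-(4-hydroxy-3,5-dimethoxyphenyl)propane-1,2-diol
Conditions: H2 (1 atm), Pd/C (10%), EtOH, rt
Reagents that add atoms: none
Why: Hydrogenolysis of the aryl and the primary alkyl benzyl ether; the benzylic carbon C7' bears no oxygen, so nothing else can be reduced.

Step 8
Reactants: 17 (2S)-3-(4-hydroxy-3,5-dimethoxyphenyl)propane-1,2-diol
Product: 18 4-{[(4S)-2,2-dimethyl-1,3-dioxolan-4-yl]methyl}-2,6-dimethoxyphenol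
Conditions: Me2C(OMe)2, PPTS (cat.), acetone, rt
Reagents that add atoms: 2,2-dimethoxypropane COC(C)(C)OC
Why: Acid-catalysed ketal exchange closes the dioxolane on the 1,2-diol; the phenol forms no stable ketal and stays free for step 9.

Step 9
Reactants: 13 (4R,5R)-2-{(1S,2S)-2-(benzyloxy)-2-[4-(benzyloxy)-3,5-dimethoxyphenyl]-1-chloroethyl}-4,5-dicyclohexyl-1,3,2-dioxaborolane; 18 4-{[(4S)-2,2-dimethyl-1,3-dioxolan-4-yl]methyl}-2,6-dimethoxyphenol
Product: 20 (4R,5R)-2-{(1R,2S)-2-(benzyloxy)-2-[4-(benzyloxy)-3,5-dimethoxyphenyl]-1-(4-{[(4S)-2,2-dimethyl-1,3-dioxolan-4-yl]methyl}-2,6-dimethoxyphenoxy)ethyl}-4,5-dicyclohexyl-1,3,2-dioxaborolane, via sodium phenolate 19 (not isolated)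
Conditions: 18 (1.5 equiv), NaH, THF, 0 °C; then 13, DMSO, 0 °C → rt
Reagents that add atoms: none
Why: Proposed new method: the phenoxide oxygen of 19 should add to the vacant orbital of boron in 13 and then shift from boron to C8 anti to the C–Cl bond, so that chloride leaves with inversion and C8 becomes (R); the closest known reaction types are the displacement of chloride in α-chloro boronic esters by alkoxides (as in step 4) and of halide in halomethyl boronic esters by phenoxides, extended here to a di-ortho-substituted phenoxide at a secondary carbon; the phenoxide is a weak base and its ortho and para carbons are blocked, so loss of HCl and C-alkylation are not expected.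

Step 10
Reactants: 20 (4R,5R)-2-{(1R,2S)-2-(benzyloxy)-2-[4-(benzyloxy)-3,5-dimethoxyphenyl]-1-(4-{[(4S)-2,2-dimethyl-1,3-dioxolan-4-yl]methyl}-2,6-dimethoxyphenoxy)ethyl}-4,5-dicyclohexyl-1,3,2-dioxaborolane; 21 bromochloromethane
Product: 25 (2R,3S)-3-(benzyloxy)-3-[4-(benzyloxy)-3,5-dimethoxyphenyl]-2-(4-{[(4S)-2,2-dimethyl-1,3-dioxolan-4-yl]methyl}-2,6-dimethoxyphenoxy)propan-1-ol, via chloromethyllithium 22 (not isolated), via lithium chloromethylborate 23 (not isolated), via homologated boronate 24 (not isolated)
Conditions: 21, n-BuLi, THF, −78 °C → rt; then 30% H2O2, 2 M NaOH, 0 °C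
Reagents that add atoms: hydrogen peroxide OO
Why: Matteson one-carbon homologation: 22, made from 21 beside the substrate, adds to boron and C8 migrates to the CH2 carbon with retention as chloride leaves. Alkaline hydrogen peroxide then converts the C9–B bond of 24 into C9–OH and releases the auxiliary 4; 24 is oxidised in the same flask because its boron is β to the aryloxy group.

Step 11
Reactants: 25 (2R,3S)-3-(benzyloxy)-3-[4-(benzyloxy)-3,5-dimethoxyphenyl]-2-(4-{[(4S)-2,2-dimethyl-1,3-dioxolan-4-yl]methyl}-2,6-dimethoxyphenoxy)propan-1-ol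
Product: 26 (2S)-3-(4-{[(1S,2R)-1-(benzyloxy)-1-[4-(benzyloxy)-3,5-dimethoxyphenyl]-3-hydroxypropan-2-yl]oxy}-3,5-dimethoxyphenyl)propane-1,2-diol
Conditions: AcOH/H2O (4:1), 40 °C
Reagents that add atoms: none
Why: Hydrolysis of the isopropylidene ketal with weak acid. O4 and O7 are still benzylated, so no quinone methide can form and C7 should not ionise.

Step 12
Reactants: 26 (2S)-3-(4-{[(1S,2R)-1-(benzyloxy)-1-[4-(benzyloxy)-3,5-dimethoxyphenyl]-3-hydroxypropan-2-yl]oxy}-3,5-dimethoxyphenyl)propane-1,2-diol
Product: 27 (2S)-3-(4-{[(1S,2R)-1,3-dihydroxy-1-(4-hydroxy-3,5-dimethoxyphenyl)propan-2-yl]oxy}-3,5-dimethoxyphenyl)propane-1,2-diol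
Conditions: H2 (1 atm), Pd/C (10%), EtOAc/EtOH, rt, stopped after uptake of 2 equiv
Reagents that add atoms: none
Why: Hydrogenolysis of the aryl benzyl ether and the O7 benzyl ether under neutral conditions. Cleavage is expected at the unhindered O–CH2Ph carbons and not at the congested secondary C7–O bond, and no acid or base is present that could epimerise the p-hydroxybenzyl alcohol.

**Compound list**

1 | 4-bromo-2,6-dimethoxyphenol | COc1cc(Br)cc(OC)c1O | starting material
2 | 2-(benzyloxy)-5-bromo-1,3-dimethoxybenzene | COc1cc(Br)cc(OC)c1OCc1ccccc1 | intermediate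
3 | dipropan-2-yl (dichloromethyl)boronate | CC(C)OB(OC(C)C)C(Cl)Cl | starting material
4 | (1R,2R)-1,2-dicyclohexylethane-1,2-diol | O[C@H](C1CCCCC1)[C@H](O)C1CCCCC1 | starting material
5 | (4R,5R)-4,5-dicyclohexyl-2-(dichloromethyl)-1,3,2-dioxaborolane | ClC(Cl)B1O[C@H](C2CCCCC2)[C@@H](C2CCCCC2)O1 | intermediate
6 | [4-(benzyloxy)-3,5-dimethoxyphenyl]lithium | COc1cc([Li])cc(OC)c1OCc1ccccc1 | intermediate
7 | lithium (4R,5R)-2-[4-(benzyloxy)-3,5-dimethoxyphenyl]-4,5-dicyclohexyl-2-(dichloromethyl)-1,3,2-dioxaborolan-2-uide | [Li+].COc1cc([B-]2(C(Cl)Cl)O[C@H](C3CCCCC3)[C@@H](C3CCCCC3)O2)cc(OC)c1OCc1ccccc1 | intermediate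
8 | (4R,5R)-2-{(S)-[4-(benzyloxy)-3,5-dimethoxyphenyl](chloro)methyl}-4,5-dicyclohexyl-1,3,2-dioxaborolane | COc1cc([C@@H](Cl)B2O[C@H](C3CCCCC3)[C@@H](C3CCCCC3)O2)cc(OC)c1OCc1ccccc1 | intermediate
9 | (4R,5R)-2-{(R)-(benzyloxy)[4-(benzyloxy)-3,5-dimethoxyphenyl]methyl}-4,5-dicyclohexyl-1,3,2-dioxaborolane | COc1cc([C@H](OCc2ccccc2)B2O[C@H](C3CCCCC3)[C@@H](C3CCCCC3)O2)cc(OC)c1OCc1ccccc1 | intermediate
10 | dichloromethane | ClCCl | starting material
11 | dichloromethyllithium | [Li]C(Cl)Cl | intermediate
12 | lithium (4R,5R)-2-{(R)-(benzyloxy)[4-(benzyloxy)-3,5-dimethoxyphenyl]methyl}-4,5-dicyclohexyl-2-(dichloromethyl)-1,3,2-dioxaborolan-2-uide | [Li+].COc1cc([C@H](OCc2ccccc2)[B-]2(C(Cl)Cl)O[C@H](C3CCCCC3)[C@@H](C3CCCCC3)O2)cc(OC)c1OCc1ccccc1 | intermediate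
13 | (4R,5R)-2-{(1S,2S)-2-(benzyloxy)-2-[4-(benzyloxy)-3,5-dimethoxyphenyl]-1-chloroethyl}-4,5-dicyclohexyl-1,3,2-dioxaborolane | COc1cc([C@H](OCc2ccccc2)[C@@H](Cl)B2O[C@H](C3CCCCC3)[C@@H](C3CCCCC3)O2)cc(OC)c1OCc1ccccc1 | intermediate
14 | (2S)-2-[(benzyloxy)methyl]oxirane | C1O[C@@H]1COCc1ccccc1 | starting material
15 | [4-(benzyloxy)-3,5-dimethoxyphenyl]magnesium bromide | COc1cc([Mg]Br)cc(OC)c1OCc1ccccc1 | intermediate
16 | (2S)-1-(benzyloxy)-3-[4-(benzyloxy)-3,5-dimethoxyphenyl]propan-2-ol | COc1cc(C[C@H](O)COCc2ccccc2)cc(OC)c1OCc1ccccc1 | intermediate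
17 | (2S)-3-(4-hydroxy-3,5-dimethoxyphenyl)propane-1,2-diol | COc1cc(C[C@H](O)CO)cc(OC)c1O | intermediate
18 | 4-{[(4S)-2,2-dimethyl-1,3-dioxolan-4-yl]methyl}-2,6-dimethoxyphenol | COc1cc(C[C@H]2COC(C)(C)O2)cc(OC)c1O | intermediate
19 | sodium 4-{[(4S)-2,2-dimethyl-1,3-dioxolan-4-yl]methyl}-2,6-dimethoxyphenolate | [Na+].COc1cc(C[C@H]2COC(C)(C)O2)cc(OC)c1[O-] | intermediate
20 | (4R,5R)-2-{(1R,2S)-2-(benzyloxy)-2-[4-(benzyloxy)-3,5-dimethoxyphenyl]-1-(4-{[(4S)-2,2-dimethyl-1,3-dioxolan-4-yl]methyl}-2,6-dimethoxyphenoxy)ethyl}-4,5-dicyclohexyl-1,3,2-dioxaborolane | COc1cc([C@H](OCc2ccccc2)[C@H](Oc2c(OC)cc(C[C@H]3COC(C)(C)O3)cc2OC)B2O[C@H](C3CCCCC3)[C@@H](C3CCCCC3)O2)cc(OC)c1OCc1ccccc1 | intermediate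
21 | bromochloromethane | ClCBr | starting material
22 | (chloromethyl)lithium | [Li]CCl | intermediate
23 | lithium (4R,5R)-2-{(1R,2S)-2-(benzyloxy)-2-[4-(benzyloxy)-3,5-dimethoxyphenyl]-1-(4-{[(4S)-2,2-dimethyl-1,3-dioxolan-4-yl]methyl}-2,6-dimethoxyphenoxy)ethyl}-2-(chloromethyl)-4,5-dicyclohexyl-1,3,2-dioxaborolan-2-uide | [Li+].COc1cc([C@H](OCc2ccccc2)[C@H](Oc2c(OC)cc(C[C@H]3COC(C)(C)O3)cc2OC)[B-]2(CCl)O[C@H](C3CCCCC3)[C@@H](C3CCCCC3)O2)cc(OC)c1OCc1ccccc1 | intermediate
24 | (4R,5R)-2-{(2R,3S)-3-(benzyloxy)-3-[4-(benzyloxy)-3,5-dimethoxyphenyl]-2-(4-{[(4S)-2,2-dimethyl-1,3-dioxolan-4-yl]methyl}-2,6-dimethoxyphenoxy)propyl}-4,5-dicyclohexyl-1,3,2-dioxaborolane | COc1cc([C@H](OCc2ccccc2)[C@H](Oc2c(OC)cc(C[C@H]3COC(C)(C)O3)cc2OC)CB2O[C@H](C3CCCCC3)[C@@H](C3CCCCC3)O2)cc(OC)c1OCc1ccccc1 | intermediate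
25 | (2R,3S)-3-(benzyloxy)-3-[4-(benzyloxy)-3,5-dimethoxyphenyl]-2-(4-{[(4S)-2,2-dimethyl-1,3-dioxolan-4-yl]methyl}-2,6-dimethoxyphenoxy)propan-1-ol | COc1cc([C@H](OCc2ccccc2)[C@@H](CO)Oc2c(OC)cc(C[C@H]3COC(C)(C)O3)cc2OC)cc(OC)c1OCc1ccccc1 | intermediate
26 | (2S)-3-(4-{[(1S,2R)-1-(benzyloxy)-1-[4-(benzyloxy)-3,5-dimethoxyphenyl]-3-hydroxypropan-2-yl]oxy}-3,5-dimethoxyphenyl)propane-1,2-diol | COc1cc([C@H](OCc2ccccc2)[C@@H](CO)Oc2c(OC)cc(C[C@H](O)CO)cc2OC)cc(OC)c1OCc1ccccc1 | intermediate
27 | (2S)-3-(4-{[(1S,2R)-1,3-dihydroxy-1-(4-hydroxy-3,5-dimethoxyphenyl)propan-2-yl]oxy}-3,5-dimethoxyphenyl)propane-1,2-diol | COc1cc([C@H](O)[C@@H](CO)Oc2c(OC)cc(C[C@H](O)CO)cc2OC)cc(OC)c1O | target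

**Step count and least certain steps**

Total: 12 steps. Longest linear sequence: 8 steps (steps 1, 3, 4, 5, 9, 10, 11, 12); step 2 supplies 5 in one operation and steps 6–8 form the ring B branch from 2.

Step 9 (proposed new method). The hindered, weakly nucleophilic phenoxide may substitute slowly. Chloride exchange would then erode the configuration at C8, or the boron-bound phenoxide may trigger loss of boron together with the β-benzyloxy group. The fallback uses only known reaction types, brings in C9 before the aryl ether, and runs from 13 to 25: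
- The Grignard reagent (i-PrO)Me2SiCH2MgCl in THF at −78 °C → rt displaces chloride with inversion and gives the silylmethyl boronate F1.
- H2O2 with KF and KHCO3 in THF/MeOH oxidises both the C–Si and the C–B bond (Tamao oxidation and boronate oxidation, each with retention) and gives the diol F2. Its C8 oxygen has the configuration opposite to that needed.
- t-BuMe2SiCl and imidazole protect the primary hydroxyl and give the silyl ether F3.
- A Mitsunobu reaction of F3 with 18 (PPh3, diisopropyl azodicarboxylate, toluene) inverts C8 and gives the aryl ether F4.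
- Bu4NF in THF then gives 25.

Step 5 (key step). Under ZnCl2 the benzylic C7–O bond may ionise and boron may leave together with the β-benzyloxy group. The bulky α-benzyloxybenzyl group may also migrate slowly, so that chloride discrimination or the configuration of the new chloride suffers. The fallback leaves the boron chain and forms the C1–C7 bond last; it runs from 18 and 6 (made from 2 as in step 3) to 25:
- Methyl (S)-glycerate is silylated at the primary hydroxyl (i-Pr3SiCl, imidazole) to give the hydroxy ester F5.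
- A Mitsunobu reaction with 18 inverts the carbinol and gives the (R)-aryloxy ester F6.
- i-Bu2AlH at −78 °C gives the aldehyde A2.
- Addition of 6 in THF at −78 °C should give mainly the anti alcohol A1 (polar Felkin–Anh model).
- NaH and BnBr give the benzyl ether F7, and Bu4NF gives 25.

Step 10. Boron and the β-aryloxy group may be lost together from 24 or from its peroxide adduct, because an aryloxide is a far better leaving group than an alkoxide. The hindered C8 may also migrate too slowly, so that the carbenoid decomposes first. The fallback turns the C8–B bond into a C8–C bond with boron leaving in the same operation; it runs from 20 to 25: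
- Zweifel olefination (vinylmagnesium bromide, THF, −78 °C; I2; NaOMe, MeOH) gives the terminal alkene F8 with retention at C8. Iodide, not the aryloxide, is the group that leaves anti to boron.
- OsO4 (cat.) with NaIO4 and 2,6-lutidine in dioxane/H2O gives the aldehyde F9.
- NaBH4 at 0 °C, applied at once, gives 25.

Step 12. Over-reduction at C7 is the risk: both C–O bonds of the O7 ether are benzylic, and ring A becomes a p-hydroxybenzyl system once its own benzyl group is gone. The fallback changes the O7 protecting group to 2-naphthylmethyl, which is cleaved by hydrogenolysis much faster than a benzyl ether; it runs from 8 to 27: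
- Sodium (naphthalen-2-yl)methoxide with 8, under the conditions of step 4, gives the naphthylmethoxy boronate F10.
- The conditions of steps 5, 9, 10 and 11 then give in turn the chloro boronate F11, the aryloxy boronate F12, the primary alcohol F13 and the triol F14.
- A short hydrogenolysis over Pd/C gives 27.

Step 3. The aryllithium may remove the acidic proton of the dichloromethyl group instead of adding to boron, or the benzylic chloride may lose configuration by chloride exchange before it is used. The fallback puts boron on ring A first and brings the carbon in as the carbanion; it runs from 2 to 8: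
- Bromine–lithium exchange on 2 (n-BuLi, THF, −78 °C), B(OiPr)3 and 1 M HCl give the boronic acid F15.
- Esterification with 4 (MgSO4, Et2O, rt) gives the aryl boronate F16.
- Dichloromethyllithium 11, made as in step 5, adds to F16 at −100 °C, and ZnCl2 then gives 8 through the same borate 7.

**Further compounds**

F1 | step 9 | (4R,5R)-2-{(1R,2R)-1-(benzyloxy)-1-[4-(benzyloxy)-3,5-dimethoxyphenyl]-3-[dimethyl(propan-2-yloxy)silyl]propan-2-yl}-4,5-dicyclohexyl-1,3,2-dioxaborolane | COc1cc([C@H](OCc2ccccc2)[C@H](C[Si](C)(C)OC(C)C)B2O[C@H](C3CCCCC3)[C@@H](C3CCCCC3)O2)cc(OC)c1OCc1ccccc1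
F2 | step 9 | (2S,3S)-3-(benzyloxy)-3-[4-(benzyloxy)-3,5-dimethoxyphenyl]propane-1,2-diol | COc1cc([C@H](OCc2ccccc2)[C@H](CO)O)cc(OC)c1OCc1ccccc1
F3 | step 9 | (1S,2S)-1-(benzyloxy)-1-[4-(benzyloxy)-3,5-dimethoxyphenyl]-3-{[tert-butyl(dimethyl)silyl]oxy}propan-2-ol | COc1cc([C@H](OCc2ccccc2)[C@H](CO[Si](C)(C)C(C)(C)C)O)cc(OC)c1OCc1ccccc1
F4 | step 9 | tert-butyl{[(2R,3S)-3-(benzyloxy)-3-[4-(benzyloxy)-3,5-dimethoxyphenyl]-2-(4-{[(4S)-2,2-dimethyl-1,3-dioxolan-4-yl]methyl}-2,6-dimethoxyphenoxy)propyl]oxy}dimethylsilane | COc1cc([C@H](OCc2ccccc2)[C@@H](CO[Si](C)(C)C(C)(C)C)Oc2c(OC)cc(C[C@H]3COC(C)(C)O3)cc2OC)cc(OC)c1OCc1ccccc1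
F5 | step 5 | methyl (2S)-2-hydroxy-3-{[tri(propan-2-yl)silyl]oxy}propanoate | COC(=O)[C@@H](O)CO[Si](C(C)C)(C(C)C)C(C)C
F6 | step 5 | methyl (2R)-2-(4-{[(4S)-2,2-dimethyl-1,3-dioxolan-4-yl]methyl}-2,6-dimethoxyphenoxy)-3-{[tri(propan-2-yl)silyl]oxy}propanoate | COC(=O)[C@@H](CO[Si](C(C)C)(C(C)C)C(C)C)Oc1c(OC)cc(C[C@H]2COC(C)(C)O2)cc1OC
F7 | step 5 | {[(2R,3S)-3-(benzyloxy)-3-[4-(benzyloxy)-3,5-dimethoxyphenyl]-2-(4-{[(4S)-2,2-dimethyl-1,3-dioxolan-4-yl]methyl}-2,6-dimethoxyphenoxy)propyl]oxy}tri(propan-2-yl)silane | COc1cc([C@H](OCc2ccccc2)[C@@H](CO[Si](C(C)C)(C(C)C)C(C)C)Oc2c(OC)cc(C[C@H]3COC(C)(C)O3)cc2OC)cc(OC)c1OCc1ccccc1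
F8 | step 10 | (4S)-4-{[4-({(3R,4S)-4-(benzyloxy)-4-[4-(benzyloxy)-3,5-dimethoxyphenyl]but-1-en-3-yl}oxy)-3,5-dimethoxyphenyl]methyl}-2,2-dimethyl-1,3-dioxolane | COc1cc([C@H](OCc2ccccc2)[C@H](Oc2c(OC)cc(C[C@H]3COC(C)(C)O3)cc2OC)C=C)cc(OC)c1OCc1ccccc1
F9 | step 10 | (2S,3S)-3-(benzyloxy)-3-[4-(benzyloxy)-3,5-dimethoxyphenyl]-2-(4-{[(4S)-2,2-dimethyl-1,3-dioxolan-4-yl]methyl}-2,6-dimethoxyphenoxy)propanal | COc1cc([C@H](OCc2ccccc2)[C@H](Oc2c(OC)cc(C[C@H]3COC(C)(C)O3)cc2OC)C=O)cc(OC)c1OCc1ccccc1
F10 | step 12 | (4R,5R)-2-{(R)-[4-(benzyloxy)-3,5-dimethoxyphenyl][(naphthalen-2-yl)methoxy]methyl}-4,5-dicyclohexyl-1,3,2-dioxaborolane | COc1cc([C@H](OCc2ccc3ccccc3c2)B2O[C@H](C3CCCCC3)[C@@H](C3CCCCC3)O2)cc(OC)c1OCc1ccccc1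
F11 | step 12 | (4R,5R)-2-{(1S,2S)-2-[4-(benzyloxy)-3,5-dimethoxyphenyl]-1-chloro-2-[(naphthalen-2-yl)methoxy]ethyl}-4,5-dicyclohexyl-1,3,2-dioxaborolane | COc1cc([C@H](OCc2ccc3ccccc3c2)[C@@H](Cl)B2O[C@H](C3CCCCC3)[C@@H](C3CCCCC3)O2)cc(OC)c1OCc1ccccc1
F12 | step 12 | (4R,5R)-2-{(1R,2S)-2-[4-(benzyloxy)-3,5-dimethoxyphenyl]-1-(4-{[(4S)-2,2-dimethyl-1,3-dioxolan-4-yl]methyl}-2,6-dimethoxyphenoxy)-2-[(naphthalen-2-yl)methoxy]ethyl}-4,5-dicyclohexyl-1,3,2-dioxaborolane | COc1cc([C@H](OCc2ccc3ccccc3c2)[C@H](Oc2c(OC)cc(C[C@H]3COC(C)(C)O3)cc2OC)B2O[C@H](C3CCCCC3)[C@@H](C3CCCCC3)O2)cc(OC)c1OCc1ccccc1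
F13 | step 12 | (2R,3S)-3-[4-(benzyloxy)-3,5-dimethoxyphenyl]-2-(4-{[(4S)-2,2-dimethyl-1,3-dioxolan-4-yl]methyl}-2,6-dimethoxyphenoxy)-3-[(naphthalen-2-yl)methoxy]propan-1-ol | COc1cc([C@H](OCc2ccc3ccccc3c2)[C@@H](CO)Oc2c(OC)cc(C[C@H]3COC(C)(C)O3)cc2OC)cc(OC)c1OCc1ccccc1
F14 | step 12 | (2S)-3-(4-{[(1S,2R)-1-[4-(benzyloxy)-3,5-dimethoxyphenyl]-3-hydroxy-1-[(naphthalen-2-yl)methoxy]propan-2-yl]oxy}-3,5-dimethoxyphenyl)propane-1,2-diol | COc1cc([C@H](OCc2ccc3ccccc3c2)[C@@H](CO)Oc2c(OC)cc(C[C@H](O)CO)cc2OC)cc(OC)c1OCc1ccccc1
F15 | step 3 | [4-(benzyloxy)-3,5-dimethoxyphenyl]boronic acid | COc1cc(B(O)O)cc(OC)c1OCc1ccccc1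
F16 | step 3 | (4R,5R)-2-[4-(benzyloxy)-3,5-dimethoxyphenyl]-4,5-dicyclohexyl-1,3,2-dioxaborolane | COc1cc(B2O[C@H](C3CCCCC3)[C@@H](C3CCCCC3)O2)cc(OC)c1OCc1ccccc1
A1 | alternative 1 | (1S,2R)-1-[4-(benzyloxy)-3,5-dimethoxyphenyl]-2-(4-{[(4S)-2,2-dimethyl-1,3-dioxolan-4-yl]methyl}-2,6-dimethoxyphenoxy)-3-{[tri(propan-2-yl)silyl]oxy}propan-1-ol | COc1cc([C@H](O)[C@@H](CO[Si](C(C)C)(C(C)C)C(C)C)Oc2c(OC)cc(C[C@H]3COC(C)(C)O3)cc2OC)cc(OC)c1OCc1ccccc1
A2 | alternative 1 | (2R)-2-(4-{[(4S)-2,2-dimethyl-1,3-dioxolan-4-yl]methyl}-2,6-dimethoxyphenoxy)-3-{[tri(propan-2-yl)silyl]oxy}propanal | O=C[C@@H](CO[Si](C(C)C)(C(C)C)C(C)C)Oc1c(OC)cc(C[C@H]2COC(C)(C)O2)cc1OC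
A3 | alternative 2 | (2S)-3-[4-(benzyloxy)-3,5-dimethoxyphenyl]-2-{4-[(2S)-2-(benzyloxy)-2-carboxyethyl]-2,6-dimethoxyphenoxy}propanoic acid | COc1cc(C[C@H](Oc2c(OC)cc(C[C@H](OCc3ccccc3)C(=O)O)cc2OC)C(=O)O)cc(OC)c1OCc1ccccc1
A4 | alternative 2 | (2Z)-3-[4-(benzyloxy)-3,5-dimethoxyphenyl]-2-{4-[(1Z)-2-(benzyloxy)-2-carboxyethenyl]-2,6-dimethoxyphenoxy}prop-2-enoic acid | COc1cc(/C=C(\Oc2c(OC)cc(/C=C(\OCc3ccccc3)C(=O)O)cc2OC)C(=O)O)cc(OC)c1OCc1ccccc1
A5 | alternative 3 | 2-{[(1S,2R)-1-(benzyloxy)-1-[4-(benzyloxy)-3,5-dimethoxyphenyl]-3-{[tert-butyl(diphenyl)silyl]oxy}propan-2-yl]oxy}-5-{[(4S)-2,2-dimethyl-1,3-dioxolan-4-yl]methyl}-3-hydroxycyclohex-2-en-1-one | COc1cc([C@H](OCc2ccccc2)[C@@H](CO[Si](C(C)(C)C)(c2ccccc2)c2ccccc2)OC2=C(O)CC(C[C@H]3COC(C)(C)O3)CC2=O)cc(OC)c1OCc1ccccc1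
A6 | alternative 3 | 2-diazo-5-{[(4S)-2,2-dimethyl-1,3-dioxolan-4-yl]methyl}cyclohexane-1,3-dione | [N-]=[N+]=C1C(=O)CC(C[C@H]2COC(C)(C)O2)CC1=O
A7 | alternative 3 | (1S,2R)-1-(benzyloxy)-1-[4-(benzyloxy)-3,5-dimethoxyphenyl]-3-{[tert-butyl(diphenyl)silyl]oxy}propan-2-ol | COc1cc([C@H](OCc2ccccc2)[C@@H](CO[Si](C(C)(C)C)(c2ccccc2)c2ccccc2)O)cc(OC)c1OCc1ccccc1
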